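## Structural features

The target is a dibenzylbutyrolactone: one γ-lactone ring (O1, C2 carbonyl, C3, C4, C5) with a 3,4-dihydroxybenzyl group on C3, a 3,4-dimethoxybenzyl group on C4 and an unsubstituted OCH2 at C5. The two stereocentres C3 and C4 are adjacent, both R, and their benzyl groups are trans on the ring. C3 is α to the carbonyl and can be equilibrated to the stable trans arrangement, whereas C4 has no acidic hydrogen and must be set absolutely. Fragile parts are the free catechol (oxidised as its anion in air), the lactone (ring opening, C3 epimerisation) and, in any intermediate with oxygen on a benzylic carbon, the electron-rich arenes, which trap a benzylic cation intramolecularly. The real difficulty is the absolute configuration of the non-epimerisable C4, together with keeping the two arenes and the two ends of the C4 unit (C5–O versus carbonyl) distinct. The key step exploits that C4 carries, besides C3, only two one-carbon branches: the lone OCH2 carbon C5 and the benzylic CH2 of the dimethoxybenzyl arm. If that benzylic carbon temporarily bears an oxygen of defined configuration, silicon can be attached there and used to hand C5 to C4 from one face; silicon and the benzylic oxygen are removed afterwards.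

## Logic of the disconnections

17 ⇒ 15 (through 16). One benzylic C–H (on the carbon between C4 and the dimethoxyphenyl ring) is traded for C–OH, and the two phenolic O–H bonds for O–benzyl. All three are benzylic C–O bonds, so a single hydrogenolysis removes them. This is why the catechol is carried as a dibenzyl ether rather than an acetal-type ether, which would need a separate acid step. The gain is that the catechol appears only in the last flask and the auxiliary benzylic oxygen costs no extra operation. The demand is that the carbinol be reduced without strong acid, because its cation would be captured by the other arene in a six-membered Friedel–Crafts closure.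

15 ⇒ 13 (through 14). The lactone bond O1–C2 is opened to an ethyl ester and a primary alcohol, and C3 is left undefined. C3 is the one centre that equilibrates, so it is cheaper to correct it at the lactone stage than to control it when the carbon skeleton is made. The gain is an open-chain diol ester in which only C4 and the carbinol carbon are defined. The demand is ring closure through the C5 hydroxyl and full equilibration to trans without touching C4.

13 ⇒ 12. C5–OH and the carbinol O–H are traced back to one silicon atom (C5–Si and O–Si). The 1,3-diol is thereby recognised as the footprint of a five-membered cyclic siloxane, and the gain is that both hydroxyls come from one ring whose relative configuration is set in a single step. The demand is an oxidative C–Si cleavage that tolerates the ester and the benzyl ethers.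

12 ⇒ 11. The strategic cut is C4–C5, together with the C3–H bond. This removes the ring and both new stereocentres and leaves a planar enoate whose only stereocentre is the carbinol. The forward step must close the ring faster than the radical is reduced, must do so 5-exo, and must deliver carbon to one face of the alkene.

11 ⇒ 9 + 10. The O–Si bond is cut, separating the radical precursor from an allylic alcohol; the gain is that the one-carbon unit C5 comes from the commercial chlorosilane 10. The silylation must not trigger a base-promoted hydrogen shift of the γ-oxygenated enoate.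

9 ⇒ 8. The carbinol C–H is cut, so no stereocentre remains and the only absolute information of the route comes from an asymmetric ketone reduction. The demand is 1,2-selectivity and a secure facial sense.

8 ⇒ 7 + 5. The C=C bond is cut (Wittig), which divides the skeleton into two aryl-bearing halves of similar size. The (E)-geometry is required because the (Z)-alcohol would lactonise, and because the CH2Ar group then sits cis to the carbinol carbon, which later enforces facial control.

7 ⇒ 6. The aldehyde C=O is traced back to a methyl C–H (Riley oxidation), which reaches a commercial ketone; the demand is oxidation of the methyl group only.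

5 ⇒ 2 + 3 (through 4). The bond between the ylide carbon and the benzylic CH2 is cut, which reaches the commercial ylide 3; the demand is C-monoalkylation of 3 by 2.

2 ⇒ 1. The C–Br bond is traced back to C–OH, which reaches a commercial alcohol; the demand is bromination without loss of the aryl benzyl ethers.

## Other disconnections considered

Alternative 1: The cut removes the two bonds of C4 that do not lead to C3 (C5–C4 and C4–CH2Ar), with C4 supplied as a one-carbon carbenoid. Forward, boronic ester A2 would take up (dichloromethyl)lithium A3, so that the benzyloxymethyl group migrates from boron to carbon with loss of chloride (C5–C4). The Grignard reagent A4 would then displace the second chloride through a second ate complex with inversion (C4–CH2Ar), giving the secondary boronic ester A1; no ring forms.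
- In its favour: C4 is set by the chiral diol unit of A2 in a reaction class with a dependable sense of induction. With the (R,R)-configured diol unit the first migration is expected to expel the pro-S chloride, and displacement of the remaining chloride with inversion then leads to the configuration of A1, which is that of C4 in the target. There is no sacrificial stereocentre, no tin and no benzylic oxygen, and C5 arrives already differentiated as a benzyl ether.
- Against it here: A1 still lacks C3, C2 and the whole catechol arm. At least two further homologations, an oxidation to the acid level and a lactonisation remain. By the same sense of induction, a second chloride displacement under the same diol unit should give the C3 epimer, so an epimerisation or a trans-selective enolate benzylation would be needed anyway. The carbenoid steps need about −100 °C, the chiral director is used stoichiometrically, and A4, an electron-rich benzylic Grignard reagent, tends to homocouple.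
- Comparison: on absolute control of C4 this alternative is the better plan, because the chosen route rests on a ketone reduction whose facial sense is less secure. Mechanistically it is a series of polar 1,2-metallate shifts rather than a radical ring closure. In step count the two are about equal; the chosen route is operationally simpler but carries one sacrificial oxygen.

Alternative 2: The cut is C3–C4 together with a bond the target does not contain, C2–C5. The lactone is viewed as the oxygen-inserted form of a cyclobutanone. Forward, the tertiary amide A7 (a 3-arylpropanamide carrying the pivaloyl-protected catechol and a C2-symmetric 2,5-dimethylpyrrolidinyl group, drawn as (2S,5S); which enantiomer serves would have to be established) would be activated by a sulfonic anhydride and a hindered pyridine base to the keteniminium salt A8 (drawn as the triflate). A8 would add stepwise across the terminal alkene of methyl eugenol A6, and aqueous work-up would give the trans-2,3-disubstituted cyclobutanone A5.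
- In its favour: it is the most convergent of the four plans. Both arylmethyl arms and the C3–C4 bond are assembled in one intermolecular step from an inexpensive allylarene, trans is the preferred arrangement at the enolisable C3, and no benzylic oxygen is introduced.
- Against it here: the C2–C5 bond must become C2–O–C5, so oxygen must be inserted on the CH2 side. Baeyer–Villiger oxidation favours migration of the more substituted α-carbon and should lead mainly to the regioisomeric lactone A10 instead of the protected target A9. A detour would consume the steps saved. Absolute control rests on the chiral amine part of A7 in an intermolecular cycloaddition with an unactivated alkene, where useful induction is not assured, and that amine part is split off on hydrolysis. The dimethoxyarene and the pivalate carbonyls are competing nucleophiles.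
- Comparison: in bond economy and step count up to the carbon skeleton this alternative is the better plan. Mechanistically it is a stepwise cationic (2+2) cycloaddition rather than a radical chain. On regiochemical security of the oxygen placement and on absolute configuration the chosen plan is safer, because the tether can deliver C5 only to C4 and the controlling carbinol can be checked before the key step.

Alternative 3: The cut is the lactone O1–C2 bond of an intermediate in which C4 carries two CH2OH groups, so only C3 must be made enantiopure and the dimethoxyphenyl ring is attached afterwards. Forward, the hydroxy acid A12 (accessible in principle by an auxiliary-controlled enolate alkylation with bromide 2) would lactonise under acid catalysis. Closure through either diastereotopic arm is reversible, and at equilibrium lactone A11, with the free CH2OH trans to the C3 benzyl group, should dominate.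
- In its favour: the relay starts from a centre that dependable auxiliary chemistry can set. No tin, no sacrificial oxygen and no chiral reagent are needed for the desymmetrisation. It uses the same trans preference that step 9 of the chosen route relies on.
- Against it here: the trans preference should be smaller for CH2OH than for a benzyl group. The acid must not epimerise C3. The bond to the dimethoxyphenyl ring must still be made by coupling an activated CH2OH (sulfonate or iodide) with lithium bis(3,4-dimethoxyphenyl)cuprate A13 next to an enolisable lactone, where elimination and ring opening compete.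
- Comparison: in absolute stereocontrol this alternative is at least the equal of the chosen plan and probably more predictable. The logic is the mirror image (C3 controls C4 there; a carbinol controls C4 and C3 follows here), and the decisive step is an equilibration under thermodynamic control rather than a kinetically controlled radical closure. Step counts are comparable. The chosen plan is preferred because both arenes enter early by robust carbonyl chemistry and no C(sp3)–C(sp2) coupling is left for the end.

Key step: step 7

Remarks on the chemistry (assumptions):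
- Step 5: aryl and alkenyl groups on the ketone are of similar size, so the facial sense is not secure. The alkenyl group, whose CH2Ar substituent lies next to the carbonyl oxygen in the s-cis enone, is assumed to be the bulkier one, but the oxazaborolidine enantiomer needed to reach the (R)-carbinol is chosen by trial. The configuration of 9 is to be confirmed through its diastereomeric α-methoxy-α-(trifluoromethyl)phenylacetates before step 6.
- Compound 1 is taken as commercially available.

## Route

Step 1
Reactants: 1 3,4-bis(benzyloxy)benzyl alcohol
Product: 2 4-(bromomethyl)-1,2-bis(benzyloxy)benzene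
Conditions: PBr3 (0.4 equiv), Et2O, 0 °C
Reagents that add atoms: phosphorus tribromide, BrP(Br)Br
Why: Bromination of a primary benzylic alcohol with PBr3 (SN2 displacement of an intermediate phosphite ester); the aryl benzyl ethers are inert under cold, brief conditions and the reactive bromide is used without chromatography.

Step 2
Reactants: 2 4-(bromomethyl)-1,2-bis(benzyloxy)benzene; 3 ethyl (triphenylphosphoranylidene)acetate
Product: 5 ethyl 3-[3,4-bis(benzyloxy)phenyl]-2-(triphenylphosphoranylidene)propanoate, via phosphonium bromide 4 (not isolated)
Conditions: CHCl3, reflux; then 1 M NaOH, CH2Cl2, 0 °C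
Reagents that add atoms: none
Why: C-Alkylation of a stabilised phosphorus ylide by a benzylic bromide gives salt 4, whose remaining α-hydrogen is removed by cold aqueous NaOH to regenerate an α-substituted ester ylide (ylide alkylation followed by deprotonation).

Step 3
Reactants: 6 3',4'-dimethoxyacetophenone
Product: 7 (3,4-dimethoxyphenyl)glyoxal
Conditions: SeO2 (1.1 equiv), 1,4-dioxane/H2O (30:1), reflux; dried by azeotropic distillation with toluene
Reagents that add atoms: selenium dioxide, O=[Se]=O
Why: Riley oxidation of the enolisable methyl group of an aryl methyl ketone to the aldehyde level; it stops there because the product has no further α-hydrogen, and the dimethoxyarene is not attacked.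

Step 4
Reactants: 7 (3,4-dimethoxyphenyl)glyoxal; 5 ethyl 3-[3,4-bis(benzyloxy)phenyl]-2-(triphenylphosphoranylidene)propanoate
Product: 8 ethyl (E)-2-[3,4-bis(benzyloxy)benzyl]-4-(3,4-dimethoxyphenyl)-4-oxobut-2-enoate
Conditions: CH2Cl2, 4 Å MS, 0 °C to rt
Reagents that add atoms: none
Why: Wittig olefination in which only the aldehyde carbonyl of the glyoxal is electrophilic enough for the stabilised ylide; reversible oxaphosphetane formation places the ester trans to the aroyl group, giving the (E)-alkene. Stoichiometric ylide, low temperature and no added base keep the double bond from drifting into conjugation with the benzyloxy-substituted ring.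

Step 5
Reactants: 8 ethyl (E)-2-[3,4-bis(benzyloxy)benzyl]-4-(3,4-dimethoxyphenyl)-4-oxobut-2-enoate
Product: 9 ethyl (R,E)-2-[3,4-bis(benzyloxy)benzyl]-4-(3,4-dimethoxyphenyl)-4-hydroxybut-2-enoate
Conditions: Me-CBS [1-methyl-3,3-diphenyltetrahydro-1H,3H-pyrrolo[1,2-c][1,3,2]oxazaborole] (0.3 equiv, whichever enantiomer delivers 9), catecholborane (1.8 equiv), toluene, −78 °C; MeOH, then pH 7 buffer
Reagents that add atoms: none
Why: Corey–Bakshi–Shibata reduction: the ketone binds to the ring boron and hydride passes from the nitrogen-bound borane through a six-membered transition state, 1,2-selectively at −78 °C, setting the carbinol stereocentre under catalyst control (enantiomer chosen as stated in the remark). The (E)-geometry prevents lactonisation onto the ester, and the work-up is kept neutral because base would shift the double bond and give the γ-keto ester.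

Step 6
Reactants: 9 ethyl (R,E)-2-[3,4-bis(benzyloxy)benzyl]-4-(3,4-dimethoxyphenyl)-4-hydroxybut-2-enoate; 10 (bromomethyl)chlorodimethylsilane
Product: 11 ethyl (R,E)-2-[3,4-bis(benzyloxy)benzyl]-4-{[(bromomethyl)dimethylsilyl]oxy}-4-(3,4-dimethoxyphenyl)but-2-enoate
Conditions: Et3N (1.5 equiv), DMAP (0.05 equiv), CH2Cl2, 0 °C, 30 min; short Florisil pad
Reagents that add atoms: none
Why: O-Silylation of a secondary alcohol by a chlorosilane under amine catalysis; Si–Cl reacts far faster than C–Br, the stereocentre is not involved, and cold, brief conditions avoid an amine-promoted 1,3-hydrogen shift. The hydrolytically labile ether is used at once.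

Step 7
Reactants: 11 ethyl (R,E)-2-[3,4-bis(benzyloxy)benzyl]-4-{[(bromomethyl)dimethylsilyl]oxy}-4-(3,4-dimethoxyphenyl)but-2-enoate
Product: 12 ethyl (2RS)-3-[3,4-bis(benzyloxy)phenyl]-2-[(4S,5R)-5-(3,4-dimethoxyphenyl)-2,2-dimethyl-1,2-oxasilolan-4-yl]propanoate
Conditions: Bu3SnH (1.3 equiv, syringe pump, 6 h), AIBN (0.15 equiv), benzene (0.01 M), 80 °C
Reagents that add atoms: none
Why: The tributyltin radical abstracts bromine from Si–CH2Br, and the nucleophilic α-silyl radical adds intramolecularly to the electron-poor β-carbon of the enoate (the future C4); this is the known class of radical cyclisations of (bromomethyl)dimethylsilyl ethers of allylic alcohols. The one ring formed, the 1,2-oxasilolane, closes 5-exo-trig; the 6-endo alternative would require attack at the fully substituted, ester-bearing α-carbon and is disfavoured sterically and by polarity. The new stereocentre C4 is controlled by the (R)-carbinol: the CH2Ar group cis to the carbinol carbon forces the carbinol C–H into the alkene plane (allylic 1,3-strain), the tether reaches only the face on which the oxygen stands, and the aryl group ends up trans to the side chain on the new ring, as the chair-like transition state with a pseudo-equatorial aryl group also predicts. The adduct radical at C3, tertiary and ester-stabilised, takes hydrogen from Bu3SnH without useful selectivity; this is accepted because C3 is equilibrated in step 9. The selectivities needed are cyclisation ahead of direct reduction (secured by slow stannane addition at high dilution and the activated acceptor), 5-exo regiochemistry and trans delivery at C4 (both secured by the substitution pattern of the alkene). Benzyl ethers, the ester and both arenes are inert to the tin radical chain, and the moisture-sensitive product is carried on crude.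

Step 8
Reactants: 12 ethyl (2RS)-3-[3,4-bis(benzyloxy)phenyl]-2-[(4S,5R)-5-(3,4-dimethoxyphenyl)-2,2-dimethyl-1,2-oxasilolan-4-yl]propanoate
Product: 13 ethyl (2RS,3R,4R)-2-[3,4-bis(benzyloxy)benzyl]-4-(3,4-dimethoxyphenyl)-4-hydroxy-3-(hydroxymethyl)butanoate
Conditions: KF (4 equiv), KHCO3 (2 equiv), 30% H2O2 (10 equiv), THF/MeOH 1:1, 25–40 °C
Reagents that add atoms: hydrogen peroxide, OO
Why: Tamao–Fleming oxidation: fluoride and the ring oxygen make silicon hypervalent, a peroxide-induced 1,2-shift turns C5–Si into C5–OH and the Si–O bond is hydrolysed, so C4 and the carbinol keep their configurations. Ester, benzyl ethers and arenes tolerate buffered H2O2; any material that has already lactonised through the primary hydroxyl converges with 13 in step 9.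

Step 9
Reactants: 13 ethyl (2RS,3R,4R)-2-[3,4-bis(benzyloxy)benzyl]-4-(3,4-dimethoxyphenyl)-4-hydroxy-3-(hydroxymethyl)butanoate
Product: 15 (3R,4R)-3-[3,4-bis(benzyloxy)benzyl]-4-[(R)-(3,4-dimethoxyphenyl)(hydroxy)methyl]dihydrofuran-2(3H)-one, via C3-epimeric hydroxy lactone 14 (not isolated)
Conditions: DBU (1.0 equiv), toluene, 80 °C
Reagents that add atoms: none
Why: DBU-mediated intramolecular transesterification closes the γ-lactone through the primary C5 hydroxyl (5-exo-trig, ethanol lost) to give 14, and reversible enolisation at C3 then equilibrates to the trans-3,4-disubstituted lactone, the favoured arrangement in this lactone class; C4 has no acidic hydrogen. A lactone closed through the benzylic oxygen would be a secondary-alkyl ester with aryl and CH2OH cis on the ring; under the same base it should remain in translactonisation equilibrium with 14 and 15 through its free primary hydroxyl, so it is expected to drain into 15 rather than accumulate.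

Step 10
Reactants: 15 (3R,4R)-3-[3,4-bis(benzyloxy)benzyl]-4-[(R)-(3,4-dimethoxyphenyl)(hydroxy)methyl]dihydrofuran-2(3H)-one
Product: 17 (3R,4R)-3-(3,4-dihydroxybenzyl)-4-(3,4-dimethoxybenzyl)dihydrofuran-2(3H)-one, via debenzylated hydroxy lactone 16 (not isolated)
Conditions: H2 (3 bar), 10% Pd/C, EtOAc/AcOH 4:1, 25–40 °C
Reagents that add atoms: none
Why: Catalytic hydrogenolysis: the two aryl benzyl ethers cleave first (16), and the remaining benzylic C–OH bond, activated by the para-methoxy group, is then reduced to CH2 on palladium in the weakly acidic medium; the lactone and both stereocentres are untouched. Acetic acid is the strongest acid allowed, because a strong acid would ionise the carbinol and the cation would be captured by the neighbouring arene.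

## Compound list

1 | 3,4-bis(benzyloxy)benzyl alcohol | OCc1ccc(OCc2ccccc2)c(OCc2ccccc2)c1 | starting material
2 | 4-(bromomethyl)-1,2-bis(benzyloxy)benzene | BrCc1ccc(OCc2ccccc2)c(OCc2ccccc2)c1 | intermediate
3 | ethyl (triphenylphosphoranylidene)acetate | CCOC(=O)C=P(c1ccccc1)(c1ccccc1)c1ccccc1 | starting material
4 | {3-[3,4-bis(benzyloxy)phenyl]-1-ethoxy-1-oxopropan-2-yl}triphenylphosphonium bromide | CCOC(=O)C(Cc1ccc(OCc2ccccc2)c(OCc2ccccc2)c1)[P+](c1ccccc1)(c1ccccc1)c1ccccc1.[Br-] | intermediate
5 | ethyl 3-[3,4-bis(benzyloxy)phenyl]-2-(triphenylphosphoranylidene)propanoate | CCOC(=O)C(Cc1ccc(OCc2ccccc2)c(OCc2ccccc2)c1)=P(c1ccccc1)(c1ccccc1)c1ccccc1 | intermediate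
6 | 3',4'-dimethoxyacetophenone | CC(=O)c1ccc(OC)c(OC)c1 | starting material
7 | (3,4-dimethoxyphenyl)glyoxal | O=CC(=O)c1ccc(OC)c(OC)c1 | intermediate
8 | ethyl (E)-2-[3,4-bis(benzyloxy)benzyl]-4-(3,4-dimethoxyphenyl)-4-oxobut-2-enoate | CCOC(=O)/C(Cc1ccc(OCc2ccccc2)c(OCc2ccccc2)c1)=C/C(=O)c1ccc(OC)c(OC)c1 | intermediate
9 | ethyl (R,E)-2-[3,4-bis(benzyloxy)benzyl]-4-(3,4-dimethoxyphenyl)-4-hydroxybut-2-enoate | CCOC(=O)/C(Cc1ccc(OCc2ccccc2)c(OCc2ccccc2)c1)=C/[C@@H](O)c1ccc(OC)c(OC)c1 | intermediate
10 | (bromomethyl)chlorodimethylsilane | C[Si](C)(Cl)CBr | starting material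
11 | ethyl (R,E)-2-[3,4-bis(benzyloxy)benzyl]-4-{[(bromomethyl)dimethylsilyl]oxy}-4-(3,4-dimethoxyphenyl)but-2-enoate | CCOC(=O)/C(Cc1ccc(OCc2ccccc2)c(OCc2ccccc2)c1)=C/[C@@H](O[Si](C)(C)CBr)c1ccc(OC)c(OC)c1 | intermediate
12 | ethyl (2RS)-3-[3,4-bis(benzyloxy)phenyl]-2-[(4S,5R)-5-(3,4-dimethoxyphenyl)-2,2-dimethyl-1,2-oxasilolan-4-yl]propanoate | C[Si]1(C)C[C@@H](C(Cc2ccc(OCc3ccccc3)c(OCc3ccccc3)c2)C(=O)OCC)[C@H](c2ccc(OC)c(OC)c2)O1 | intermediate
13 | ethyl (2RS,3R,4R)-2-[3,4-bis(benzyloxy)benzyl]-4-(3,4-dimethoxyphenyl)-4-hydroxy-3-(hydroxymethyl)butanoate | CCOC(=O)C(Cc1ccc(OCc2ccccc2)c(OCc2ccccc2)c1)[C@H](CO)[C@@H](O)c1ccc(OC)c(OC)c1 | intermediate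
14 | (3RS,4R)-3-[3,4-bis(benzyloxy)benzyl]-4-[(R)-(3,4-dimethoxyphenyl)(hydroxy)methyl]dihydrofuran-2(3H)-one | COc1ccc([C@H](O)[C@H]2COC(=O)C2Cc2ccc(OCc3ccccc3)c(OCc3ccccc3)c2)cc1OC | intermediate
15 | (3R,4R)-3-[3,4-bis(benzyloxy)benzyl]-4-[(R)-(3,4-dimethoxyphenyl)(hydroxy)methyl]dihydrofuran-2(3H)-one | COc1ccc([C@H](O)[C@H]2COC(=O)[C@@H]2Cc2ccc(OCc3ccccc3)c(OCc3ccccc3)c2)cc1OC | intermediate
16 | (3R,4R)-3-(3,4-dihydroxybenzyl)-4-[(R)-(3,4-dimethoxyphenyl)(hydroxy)methyl]dihydrofuran-2(3H)-one | COc1ccc([C@H](O)[C@H]2COC(=O)[C@@H]2Cc2ccc(O)c(O)c2)cc1OC | intermediate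
17 | (3R,4R)-3-(3,4-dihydroxybenzyl)-4-(3,4-dimethoxybenzyl)dihydrofuran-2(3H)-one (3'-O-demethylarctigenin) | COc1ccc(C[C@H]2COC(=O)[C@@H]2Cc2ccc(O)c(O)c2)cc1OC | target

## Step count and least certain steps

Total step count: 10. Longest linear sequence: 9 steps (1 → 2 → 5 → 8 → 9 → 11 → 12 → 13 → 15 → 17); the branch 6 → 7 joins at step 4.

Step 7 (key step). The most likely failure is hydrogen transfer from the stannane to the α-silyl radical before ring closure, or hydrolytic loss of the tether; less likely is insufficient facial discrimination at C4. The fallback delivers C5 intermolecularly with a copper reagent and sets out from 8. Reduction of 8 with the enantiomeric oxazaborolidine (the one that leads to the (S)-carbinol) and catecholborane should give ethyl (S,E)-2-[3,4-bis(benzyloxy)benzyl]-4-(3,4-dimethoxyphenyl)-4-hydroxybut-2-enoate F1. Silylation (tert-butyldimethylsilyl chloride, imidazole, DMF) gives ethyl (S,E)-2-[3,4-bis(benzyloxy)benzyl]-4-[(tert-butyldimethylsilyl)oxy]-4-(3,4-dimethoxyphenyl)but-2-enoate F2. (Isopropoxydimethylsilyl)methylmagnesium chloride with CuBr·SMe2 and Me3SiCl in THF at −78 to −30 °C should add the masked hydroxymethyl group to the β-carbon to give ethyl (2RS,3S,4S)-2-[3,4-bis(benzyloxy)benzyl]-4-[(tert-butyldimethylsilyl)oxy]-4-(3,4-dimethoxyphenyl)-3-{[dimethyl(propan-2-yloxy)silyl]methyl}butanoate F3. With the carbinol hydrogen in the alkene plane and the silyloxy group antiperiplanar to the incoming nucleophile, carbon should enter on the face away from oxygen, which is why the antipodal carbinol is used; this facial sense is less certain because the aryl group competes for the anti position, and the α-substituted enoate is a sluggish acceptor. Tamao–Fleming oxidation (KF, KHCO3, H2O2) should give ethyl (2RS,3R,4S)-2-[3,4-bis(benzyloxy)benzyl]-4-[(tert-butyldimethylsilyl)oxy]-4-(3,4-dimethoxyphenyl)-3-(hydroxymethyl)butanoate F4. Desilylation with Bu4NF should give ethyl (2RS,3R,4S)-2-[3,4-bis(benzyloxy)benzyl]-4-(3,4-dimethoxyphenyl)-4-hydroxy-3-(hydroxymethyl)butanoate F5. DBU in toluene should give (3R,4R)-3-[3,4-bis(benzyloxy)benzyl]-4-[(S)-(3,4-dimethoxyphenyl)(hydroxy)methyl]dihydrofuran-2(3H)-one F6. Hydrogenolysis as in step 10 then returns to the route at 17.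

Step 5. The most likely failure is poor facial selectivity, because the aryl and alkenyl substituents are of similar steric demand, together with competing conjugate reduction of the doubly activated alkene. The fallback replaces asymmetric catalysis by resolution and sets out from 8. Luche reduction (NaBH4, CeCl3·7H2O, MeOH, −40 °C) should give racemic ethyl (E)-2-[3,4-bis(benzyloxy)benzyl]-4-(3,4-dimethoxyphenyl)-4-hydroxybut-2-enoate F7. The enantiomers are separated by preparative chromatography on a polysaccharide-based chiral stationary phase. The (R)-enantiomer is 9, where the route is rejoined; the other enantiomer is returned to 8 with MnO2.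

Step 10. The most likely failure is incomplete cleavage of the benzylic C–OH bond after fast debenzylation, or, if acidity is raised to force it, ionisation and ring closure onto the catechol ring. The fallback activates the leaving group and sets out from 15. Acetylation (Ac2O, pyridine, DMAP) should give (R)-{(3R,4R)-4-[3,4-bis(benzyloxy)benzyl]-5-oxooxolan-3-yl}(3,4-dimethoxyphenyl)methyl acetate F8. This is hydrogenolysed together with the benzyl ethers over 10% Pd/C in neutral ethyl acetate, acetate being a far better leaving group on palladium than hydroxide. The route is rejoined at 17.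

Step 9. The most likely failure is acyl migration to the benzylic oxygen or incomplete equilibration at C3, leaving a mixture of lactones. The fallback changes the order so that only one lactone can form, and sets out from 13. Hydrogenolysis as in step 10 removes the benzylic oxygen and the benzyl ethers first and should give ethyl (2RS,3R)-2-(3,4-dihydroxybenzyl)-4-(3,4-dimethoxyphenyl)-3-(hydroxymethyl)butanoate F9, in which only one hydroxyl can reach the ester. Warming in toluene with a trace of 4-toluenesulfonic acid should close it to (3RS,4R)-3-(3,4-dihydroxybenzyl)-4-(3,4-dimethoxybenzyl)dihydrofuran-2(3H)-one F10. Equilibration with DBU in degassed THF under argon, followed by acidification, should give 17 directly. The catecholate must be kept strictly free of oxygen.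

## Further compounds

F1 | step 7 | ethyl (S,E)-2-[3,4-bis(benzyloxy)benzyl]-4-(3,4-dimethoxyphenyl)-4-hydroxybut-2-enoate | CCOC(=O)/C(Cc1ccc(OCc2ccccc2)c(OCc2ccccc2)c1)=C/[C@H](O)c1ccc(OC)c(OC)c1
F2 | step 7 | ethyl (S,E)-2-[3,4-bis(benzyloxy)benzyl]-4-[(tert-butyldimethylsilyl)oxy]-4-(3,4-dimethoxyphenyl)but-2-enoate | CCOC(=O)/C(Cc1ccc(OCc2ccccc2)c(OCc2ccccc2)c1)=C/[C@H](O[Si](C)(C)C(C)(C)C)c1ccc(OC)c(OC)c1
F3 | step 7 | ethyl (2RS,3S,4S)-2-[3,4-bis(benzyloxy)benzyl]-4-[(tert-butyldimethylsilyl)oxy]-4-(3,4-dimethoxyphenyl)-3-{[dimethyl(propan-2-yloxy)silyl]methyl}butanoate | CCOC(=O)C(Cc1ccc(OCc2ccccc2)c(OCc2ccccc2)c1)[C@H](C[Si](C)(C)OC(C)C)[C@H](O[Si](C)(C)C(C)(C)C)c1ccc(OC)c(OC)c1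
F4 | step 7 | ethyl (2RS,3R,4S)-2-[3,4-bis(benzyloxy)benzyl]-4-[(tert-butyldimethylsilyl)oxy]-4-(3,4-dimethoxyphenyl)-3-(hydroxymethyl)butanoate | CCOC(=O)C(Cc1ccc(OCc2ccccc2)c(OCc2ccccc2)c1)[C@H](CO)[C@H](O[Si](C)(C)C(C)(C)C)c1ccc(OC)c(OC)c1
F5 | step 7 | ethyl (2RS,3R,4S)-2-[3,4-bis(benzyloxy)benzyl]-4-(3,4-dimethoxyphenyl)-4-hydroxy-3-(hydroxymethyl)butanoate | CCOC(=O)C(Cc1ccc(OCc2ccccc2)c(OCc2ccccc2)c1)[C@H](CO)[C@H](O)c1ccc(OC)c(OC)c1
F6 | step 7 | (3R,4R)-3-[3,4-bis(benzyloxy)benzyl]-4-[(S)-(3,4-dimethoxyphenyl)(hydroxy)methyl]dihydrofuran-2(3H)-one | COc1ccc([C@@H](O)[C@H]2COC(=O)[C@@H]2Cc2ccc(OCc3ccccc3)c(OCc3ccccc3)c2)cc1OC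
F7 | step 5 | racemic ethyl (E)-2-[3,4-bis(benzyloxy)benzyl]-4-(3,4-dimethoxyphenyl)-4-hydroxybut-2-enoate | CCOC(=O)/C(Cc1ccc(OCc2ccccc2)c(OCc2ccccc2)c1)=C/C(O)c1ccc(OC)c(OC)c1
F8 | step 10 | (R)-{(3R,4R)-4-[3,4-bis(benzyloxy)benzyl]-5-oxooxolan-3-yl}(3,4-dimethoxyphenyl)methyl acetate | COc1ccc([C@H](OC(C)=O)[C@H]2COC(=O)[C@@H]2Cc2ccc(OCc3ccccc3)c(OCc3ccccc3)c2)cc1OC
F9 | step 9 | ethyl (2RS,3R)-2-(3,4-dihydroxybenzyl)-4-(3,4-dimethoxyphenyl)-3-(hydroxymethyl)butanoate | CCOC(=O)C(Cc1ccc(O)c(O)c1)[C@H](CO)Cc1ccc(OC)c(OC)c1
F10 | step 9 | (3RS,4R)-3-(3,4-dihydroxybenzyl)-4-(3,4-dimethoxybenzyl)dihydrofuran-2(3H)-one | COc1ccc(C[C@H]2COC(=O)C2Cc2ccc(O)c(O)c2)cc1OC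
A1 | alternative 1 | (4R,5R)-2-[(2S)-1-(benzyloxy)-3-(3,4-dimethoxyphenyl)propan-2-yl]-4,5-dicyclohexyl-1,3,2-dioxaborolane | COc1ccc(C[C@H](B2O[C@H](C3CCCCC3)[C@@H](C3CCCCC3)O2)COCc2ccccc2)cc1OC
A2 | alternative 1 | (4R,5R)-2-[(benzyloxy)methyl]-4,5-dicyclohexyl-1,3,2-dioxaborolane | C(OCc1ccccc1)B1O[C@H](C2CCCCC2)[C@@H](C2CCCCC2)O1
A3 | alternative 1 | (dichloromethyl)lithium | [Li]C(Cl)Cl
A4 | alternative 1 | 3,4-dimethoxybenzylmagnesium chloride | COc1ccc(C[Mg]Cl)cc1OC
A5 | alternative 2 | (2R,3S)-2-[3,4-bis(pivaloyloxy)benzyl]-3-(3,4-dimethoxybenzyl)cyclobutan-1-one | COc1ccc(C[C@H]2CC(=O)[C@@H]2Cc2ccc(OC(=O)C(C)(C)C)c(OC(=O)C(C)(C)C)c2)cc1OC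
A6 | alternative 2 | methyl eugenol (4-allyl-1,2-dimethoxybenzene) | C=CCc1ccc(OC)c(OC)c1
A7 | alternative 2 | 4-{3-[(2S,5S)-2,5-dimethylpyrrolidin-1-yl]-3-oxopropyl}-1,2-phenylene bis(2,2-dimethylpropanoate) | C[C@H]1CC[C@H](C)N1C(=O)CCc1ccc(OC(=O)C(C)(C)C)c(OC(=O)C(C)(C)C)c1
A8 | alternative 2 | (2S,5S)-1-{3-[3,4-bis(pivaloyloxy)phenyl]prop-1-en-1-ylidene}-2,5-dimethylpyrrolidin-1-ium trifluoromethanesulfonate | C[C@H]1CC[C@H](C)[N+]1=C=CCc1ccc(OC(=O)C(C)(C)C)c(OC(=O)C(C)(C)C)c1.[O-]S(=O)(=O)C(F)(F)F
A9 | alternative 2 | 4-{[(3R,4R)-4-(3,4-dimethoxybenzyl)-2-oxooxolan-3-yl]methyl}-1,2-phenylene bis(2,2-dimethylpropanoate) | COc1ccc(C[C@H]2COC(=O)[C@@H]2Cc2ccc(OC(=O)C(C)(C)C)c(OC(=O)C(C)(C)C)c2)cc1OC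
A10 | alternative 2 | (4S,5R)-5-[3,4-bis(pivaloyloxy)benzyl]-4-(3,4-dimethoxybenzyl)dihydrofuran-2(3H)-one | COc1ccc(C[C@H]2CC(=O)O[C@@H]2Cc2ccc(OC(=O)C(C)(C)C)c(OC(=O)C(C)(C)C)c2)cc1OC
A11 | alternative 3 | (3R,4S)-3-[3,4-bis(benzyloxy)benzyl]-4-(hydroxymethyl)dihydrofuran-2(3H)-one | OC[C@H]1COC(=O)[C@@H]1Cc1ccc(OCc2ccccc2)c(OCc2ccccc2)c1
A12 | alternative 3 | (R)-2-[3,4-bis(benzyloxy)benzyl]-4-hydroxy-3-(hydroxymethyl)butanoic acid | OCC(CO)[C@@H](Cc1ccc(OCc2ccccc2)c(OCc2ccccc2)c1)C(=O)O
A13 | alternative 3 | lithium bis(3,4-dimethoxyphenyl)cuprate | [Li+].COc1ccc([Cu-]c2ccc(OC)c(OC)c2)cc1OC
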